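**Retrosynthetic overview**
- The strategy rests on ring A: methoxy groups at C6, C7 and C8, the ring oxygen on C8a para to C6, H on C5 and the C4 carbon on C4a. This is a 4-methoxyphenol with an ortho carbon substituent, the pattern that an alkenyl(methoxy)carbene, a terminal alkyne and one CO assemble.
- Ring C is opened at O1–C2 (acid cyclodehydration) and at C3–C4 (aldol addition, then oxidation of C4). This leads to 2-hydroxy-3,4,5-trimethoxybenzaldehyde and the bought ring B ketone 2-methoxy-1-(4-methoxyphenyl)ethanone.
- Ring A is opened at C5–C6, C4a–C8a and C8–C8a into the trimethoxy carbene complex 6 (C6, C7, C8), one CO ligand (C8a) and 3,3-diethoxyprop-1-yne (C5, C4a and, as the acetal, C4).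
- Order of ring formation: ring A in step 3, ring C in step 8; ring B is bought.

Key step: step 3

Assumption: enol ether 2 is taken as the Z isomer, the thermodynamically preferred geometry of a 1,2-dialkoxyethene. Any E isomer carried along should converge on the same arene, because both alkene carbons become sp2 carbons of ring A. The target has no stereocentre; the two stereocentres of aldol adduct 14 are removed in steps 7 and 8.

**Step 1**
Reactants: 1 1,1,2-trimethoxyethane
Product: 2 (Z)-1,2-dimethoxyethene
Conditions: Me3SiOTf, i-Pr2NEt, CH2Cl2, −20 °C to rt; fractional distillation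
Reagents that add atoms: none
Why: Silyl triflate/amine-mediated conversion of a dimethyl acetal into its methyl enol ether: Me3SiOTf ionises the acetal to an oxocarbenium ion, the hindered amine removes the C2 proton, and the cis isomer is the favoured geometry of a 1,2-dialkoxyethene.

**Step 2**
Reactants: 2 (Z)-1,2-dimethoxyethene; 3 chromium hexacarbonyl Cr(CO)6
Product: 6 pentacarbonyl[(Z)-1,2,3-trimethoxyprop-2-en-1-ylidene]chromium, via vinyllithium 4 (not isolated), via lithium acylchromate 5 (not isolated)
Conditions: t-BuLi, THF, −78 to −40 °C; Cr(CO)6, −78 to 0 °C; then Me3OBF4, CH2Cl2, 0 °C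
Reagents that add atoms: trimethyloxonium tetrafluoroborate Me3OBF4, C[O+](C)C.F[B-](F)(F)F
Why: Fischer carbene synthesis: vinylic deprotonation next to oxygen (as with methyl vinyl ether or 5,6-dihydro-1,4-dioxin) gives a configurationally stable vinyllithium that adds to a CO ligand of Cr(CO)6, and O-methylation of the acylchromate by the hard oxonium salt gives the methoxycarbene with the alkene geometry retained.

**Step 3**
Reactants: 6 pentacarbonyl[(Z)-1,2,3-trimethoxyprop-2-en-1-ylidene]chromium; 7 3,3-diethoxyprop-1-yne
Product: 9 6-(diethoxymethyl)-2,3,4-trimethoxyphenol, via arene tricarbonylchromium complex 8 (not isolated)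
Conditions: 7 (excess), THF, 50 °C, Ar; then air, Et2O, rt; crude product or Et3N-deactivated SiO2
Reagents that add atoms: none
Why: Thermal loss of one CO from 6 lets the alkyne coordinate and insert into the Cr=C bond with its unsubstituted carbon bonded to the former carbene carbon (C5–C6), and CO insertion then gives a chromium-bound dienylketene (C4a–C8a). A 6π electrocyclisation of this ketene onto the methoxy-bearing alkene terminus closes ring A (C8–C8a), and tautomerisation of the cyclohexadienone gives the phenol as its Cr(CO)3 complex 8, which air decomplexes. This is the Dötz benzannulation of an alkenyl(methoxy)carbene chromium complex with a terminal alkyne, a known reaction type, and it forms no stereocentre. The regiochemistry needed, acetal carbon ortho to the new hydroxyl, follows from the usual steric preference that keeps the larger alkyne substituent away from the carbene carbon during insertion. Phenol formation over cyclopentannulation is favoured by the methoxy (not amino) carbene, by THF and by moderate temperature, and the β-hydrogen needed for aromatisation is present on the terminal alkene carbon. Demetalation by air instead of Ce(NH4)2(NO3)6 keeps the 4-methoxyphenol from being oxidised to a quinone, and the neutral medium spares the acetal.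

**Step 4**
Reactants: 9 6-(diethoxymethyl)-2,3,4-trimethoxyphenol
Product: 10 2-hydroxy-3,4,5-trimethoxybenzaldehyde
Conditions: 1 M HCl, THF, rt
Reagents that add atoms: water, O
Why: Acid-catalysed hydrolysis of an aryl diethyl acetal, which is fast at room temperature for this electron-rich ortho-hydroxy acetal while the aryl methyl ethers are inert.

**Step 5**
Reactants: 10 2-hydroxy-3,4,5-trimethoxybenzaldehyde
Product: 11 2-(methoxymethoxy)-3,4,5-trimethoxybenzaldehyde
Conditions: MOMCl, i-Pr2NEt, CH2Cl2, 0 °C to rt
Reagents that add atoms: chloromethyl methyl ether (MOMCl), COCCl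
Why: O-Alkylation of the phenol with MOMCl and Hünig's base, standard for salicylaldehydes; the MOM ether prevents phenoxide deactivation of the aldehyde in step 6 and phenol oxidation in step 7, and it is removed by the acid of step 8.

**Step 6**
Reactants: 12 2-methoxy-1-(4-methoxyphenyl)ethanone; 11 2-(methoxymethoxy)-3,4,5-trimethoxybenzaldehyde
Product: 14 3-hydroxy-2-methoxy-1-(4-methoxyphenyl)-3-[2-(methoxymethoxy)-3,4,5-trimethoxyphenyl]propan-1-one (diastereomer mixture), via lithium enolate 13 (not isolated)
Conditions: LiN(i-Pr)2, THF, −78 °C; then 11; AcOH quench, −78 °C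
Reagents that add atoms: none
Why: Directed aldol addition of the preformed, chelated lithium enolate of an α-methoxy aryl ketone to a non-enolisable aldehyde forms the C3–C4 bond; the two new stereocentres arise without control, which does not matter because both are removed in steps 7 and 8.

**Step 7**
Reactants: 14 3-hydroxy-2-methoxy-1-(4-methoxyphenyl)-3-[2-(methoxymethoxy)-3,4,5-trimethoxyphenyl]propan-1-one
Product: 15 2-methoxy-1-(4-methoxyphenyl)-3-[2-(methoxymethoxy)-3,4,5-trimethoxyphenyl]propane-1,3-dione
Conditions: Dess–Martin periodinane, CH2Cl2, rt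
Reagents that add atoms: none
Why: Dess–Martin oxidation of a secondary benzylic β-hydroxy ketone to the 1,3-diketone under near-neutral conditions that spare the MOM acetal and the electron-rich arenes.

**Step 8**
Reactants: 15 2-methoxy-1-(4-methoxyphenyl)-3-[2-(methoxymethoxy)-3,4,5-trimethoxyphenyl]propane-1,3-dione
Product: 18 auranetin (3,6,7,8-tetramethoxy-2-(4-methoxyphenyl)-4H-chromen-4-one), via phenolic diketone 16 (not isolated), via hemiketal 17 (not isolated)
Conditions: conc. HCl, MeOH, 60 °C
Reagents that add atoms: none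
Why: Acid methanolysis removes the MOM group, the freed phenol adds to the distal aroyl carbonyl to give the six-membered hemiketal, and dehydration gives the γ-pyrone, the cyclodehydration that ends a Baker–Venkataraman flavone synthesis.

**Compound list**
1 | 1,1,2-trimethoxyethane | COCC(OC)OC | starting material
2 | (Z)-1,2-dimethoxyethene | CO/C=C\OC | intermediate
3 | chromium hexacarbonyl Cr(CO)6 | O=C=[Cr](=C=O)(=C=O)(=C=O)(=C=O)=C=O | starting material
4 | [(Z)-1,2-dimethoxyethenyl]lithium | CO/C=C(\OC)[Li] | intermediate (not isolated)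
5 | lithium pentacarbonyl[(Z)-2,3-dimethoxyprop-2-enoyl]chromate | CO/C=C(\OC)C([O-])=[Cr](=C=O)(=C=O)(=C=O)(=C=O)=C=O.[Li+] | intermediate (not isolated)
6 | pentacarbonyl[(Z)-1,2,3-trimethoxyprop-2-en-1-ylidene]chromium | CO/C=C(\OC)C(OC)=[Cr](=C=O)(=C=O)(=C=O)(=C=O)=C=O | intermediate
7 | 3,3-diethoxyprop-1-yne | C#CC(OCC)OCC | starting material
8 | tricarbonyl[η6-6-(diethoxymethyl)-2,3,4-trimethoxyphenol]chromium (Cr(CO)3 unit bound to the face of ring A, written as a separate fragment) | CCOC(OCC)c1cc(OC)c(OC)c(OC)c1O.O=C=[Cr](=C=O)=C=O | intermediate (not isolated)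
9 | 6-(diethoxymethyl)-2,3,4-trimethoxyphenol | CCOC(OCC)c1cc(OC)c(OC)c(OC)c1O | intermediate
10 | 2-hydroxy-3,4,5-trimethoxybenzaldehyde | O=Cc1cc(OC)c(OC)c(OC)c1O | intermediate
11 | 2-(methoxymethoxy)-3,4,5-trimethoxybenzaldehyde | COCOc1c(OC)c(OC)c(OC)cc1C=O | intermediate
12 | 2-methoxy-1-(4-methoxyphenyl)ethanone | COCC(=O)c1ccc(OC)cc1 | starting material
13 | lithium (Z)-2-methoxy-1-(4-methoxyphenyl)ethenolate | CO/C=C(\[O-])c1ccc(OC)cc1.[Li+] | intermediate (not isolated)
14 | 3-hydroxy-2-methoxy-1-(4-methoxyphenyl)-3-[2-(methoxymethoxy)-3,4,5-trimethoxyphenyl]propan-1-one (racemic diastereomer mixture) | COCOc1c(OC)c(OC)c(OC)cc1C(O)C(OC)C(=O)c1ccc(OC)cc1 | intermediate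
15 | 2-methoxy-1-(4-methoxyphenyl)-3-[2-(methoxymethoxy)-3,4,5-trimethoxyphenyl]propane-1,3-dione (racemic) | COCOc1c(OC)c(OC)c(OC)cc1C(=O)C(OC)C(=O)c1ccc(OC)cc1 | intermediate
16 | 1-(2-hydroxy-3,4,5-trimethoxyphenyl)-2-methoxy-3-(4-methoxyphenyl)propane-1,3-dione | COc1ccc(cc1)C(=O)C(OC)C(=O)c1cc(OC)c(OC)c(OC)c1O | intermediate (not isolated)
17 | 2-hydroxy-3,6,7,8-tetramethoxy-2-(4-methoxyphenyl)-2,3-dihydro-4H-chromen-4-one (isomer mixture) | COc1ccc(cc1)C1(O)Oc2c(OC)c(OC)c(OC)cc2C(=O)C1OC | intermediate (not isolated)
18 | auranetin, 3,6,7,8-tetramethoxy-2-(4-methoxyphenyl)-4H-chromen-4-one | COc1ccc(-c2oc3c(OC)c(OC)c(OC)cc3c(=O)c2OC)cc1 | target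

**Step count**
Total: 8 steps. Longest linear sequence: 8 steps (1 to 18). Compounds 3, 7 and 12 enter as bought materials.

**Steps most likely to fail**

1. Step 3 (benzannulation). The donor-rich, push–pull stabilised carbene may lose CO only sluggishly, or after alkyne insertion the vinylcarbene may close without CO insertion (cyclopentannulation), so that ring A is not formed as the phenol. The fallback sets out from alkyne 7 and comes back to the route at phenol 9; it replaces the chromium carbene by a cyclobutenone that opens thermally to the same kind of dienylketene. Radical hydrostannation of 7 (Bu3SnH, AIBN, 80 °C) should give (E)-tributyl(3,3-diethoxyprop-1-enyl)stannane F1. Tin–lithium exchange (n-BuLi, THF, −78 °C) gives (E)-3,3-diethoxyprop-1-enyllithium F2. F2 adds to one carbonyl of dimethyl squarate (3,4-dimethoxycyclobut-3-ene-1,2-dione) to give 4-[(E)-3,3-diethoxyprop-1-enyl]-4-hydroxy-2,3-dimethoxycyclobut-2-en-1-one F3. O-Methylation (MeI, Ag2O) gives 4-[(E)-3,3-diethoxyprop-1-enyl]-2,3,4-trimethoxycyclobut-2-en-1-one F4. Heating F4 in toluene at 110 °C (Moore rearrangement) should open the four-membered ring with the methoxy group rotating outward; 6π closure onto the alkenyl terminus and tautomerisation then give 9. The ring carbonyl becomes C8a–OH, the three methoxy carbons become C8, C7 and C6, and the alkenyl carbons become C5 and C4a.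

2. Step 2 (carbene complex). Anti β-elimination of LiOMe from vinyllithium 4 may outrun its addition to Cr(CO)6, or metalation may be incomplete. The fallback sets out from 2 and 3 and comes back at 6, avoiding the organolithium. Acylation of 2 with oxalyl chloride followed by warming, with loss of HCl and CO (the known route from enol ethers to 3-alkoxyacryloyl chlorides), should give (Z)-2,3-dimethoxyprop-2-enoyl chloride F5. Reduction of 3 with potassium graphite C8K in THF gives dipotassium pentacarbonylchromate K2Cr(CO)5 F6. Acylation of F6 with F5 at −78 °C gives potassium pentacarbonyl[(Z)-2,3-dimethoxyprop-2-enoyl]chromate F7, and O-methylation with Me3OBF4 gives 6.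

3. Step 6 (aldol addition). The hindered, electron-rich aldehyde may add slowly and the aldolate may revert or dehydrate, so that conversion to 14 stalls. The fallback sets out from 11 and comes back at diketone 15, which makes step 7 unnecessary; it forms the C3–C4 bond by acylation instead of aldol addition. Pinnick oxidation of 11 (NaClO2, NaH2PO4, 2-methylbut-2-ene, t-BuOH/H2O) gives 2-(methoxymethoxy)-3,4,5-trimethoxybenzoic acid F8. 1,1'-Carbonyldiimidazole in THF converts F8 into 1H-imidazol-1-yl[2-(methoxymethoxy)-3,4,5-trimethoxyphenyl]methanone F9. C-Acylation of enolate 13 (two equivalents, from 12 and LiN(i-Pr)2, THF, −78 °C to 0 °C) with F9 gives 15.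

**Further compounds**
F1 | step 3 | (E)-tributyl(3,3-diethoxyprop-1-enyl)stannane | CCCC[Sn](CCCC)(CCCC)/C=C/C(OCC)OCC
F2 | step 3 | (E)-3,3-diethoxyprop-1-enyllithium | [Li]/C=C/C(OCC)OCC
F3 | step 3 | 4-[(E)-3,3-diethoxyprop-1-enyl]-4-hydroxy-2,3-dimethoxycyclobut-2-en-1-one (racemic) | COC1=C(OC)C(O)(/C=C/C(OCC)OCC)C1=O
F4 | step 3 | 4-[(E)-3,3-diethoxyprop-1-enyl]-2,3,4-trimethoxycyclobut-2-en-1-one (racemic) | COC1=C(OC)C(OC)(/C=C/C(OCC)OCC)C1=O
F5 | step 2 | (Z)-2,3-dimethoxyprop-2-enoyl chloride | CO/C=C(\OC)C(Cl)=O
F6 | step 2 | dipotassium pentacarbonylchromate K2Cr(CO)5 | [K+].[K+].O=C=[Cr-2](=C=O)(=C=O)(=C=O)=C=O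
F7 | step 2 | potassium pentacarbonyl[(Z)-2,3-dimethoxyprop-2-enoyl]chromate | CO/C=C(\OC)C([O-])=[Cr](=C=O)(=C=O)(=C=O)(=C=O)=C=O.[K+]
F8 | step 6 | 2-(methoxymethoxy)-3,4,5-trimethoxybenzoic acid | COCOc1c(OC)c(OC)c(OC)cc1C(O)=O
F9 | step 6 | 1H-imidazol-1-yl[2-(methoxymethoxy)-3,4,5-trimethoxyphenyl]methanone | COCOc1c(OC)c(OC)c(OC)cc1C(=O)n1ccnc1
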